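Start with a conservation law: a charged free monomer ends up free, in chains, as isomer, dormant or quenched, and you read only the first three.

the same everywhere: initiator 0.16 mol%

|  | free monomer | protic impurity | remark | time |
|---|---|---|---|---|
| Tuesday's | 0.67 M | 0.30 M | run made earlier |  |
| Sunday's | 1.5 M | 0.30 M | run made earlier |  |
| autumn | 1.0 M | 0.300 M |  | 20 min |
| dusk | 1.0 M | 0.300 M |  | 40 min |

| run | time / min | monomer in chains / % | free monomer / % | isomer of the product / % |
|---|---|---|---|---|
| Tuesday's | 3.00 | 2.3 | 76.1 | 0 |
| Tuesday's | 8.00 | 5.7 | 60.2 | 0.8 |
| Tuesday's | 15.0 | 8.7 | 50.4 | 1.2 |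
| Tuesday's | 25.0 | 11.9 | 42.7 | 2.2 |
| Sunday's | 6.00 | 7.1 | 64.1 | 0.3 |
| Sunday's | 12.0 | 10.6 | 54.4 | 1.4 |
| Sunday's | 20.0 | 15.7 | 47.7 | 3.0 |
| Sunday's | 25.0 | 18.1 | 44.6 | 3.9 |

(standard deviation of a reading: 0.3 percentage points)

- reactions considered so far: initiator -> 2 initiating radical; free monomer + initiating radical -> growing radical + monomer in chains; free monomer + growing radical -> monomer in chains + growing radical; 2 growing radical -> dead chain; free monomer <-> dormant form; protic impurity + free monomer -> quenched substrate; monomer in chains <-> isomer of the product
- a reading of free monomer is of its free form alone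

* which of these there is most of at the end, counted by the free monomer in it, autumn (monomer in chains / free monomer / isomer of the product)
* which of these there is most of at the end, counted by the free monomer in it, dusk (monomer in chains / free monomer / isomer of the product)
* the largest of these amounts at the end, in percent of the free monomer charged, autumn
* the largest of these amounts at the end, in percent of the free monomer charged, dusk

Take the last row of Sunday's table. Its three columns leave 33.4% of the charge unseen. Each protic impurity takes one free monomer, so quenching accounts for 20.0% of Sunday's charge at the very most, and the rest is dormant. Divide that rest by the free monomer column and you get 0.300. This is the low end of the dormant ratio, c(dormant form)/c(free monomer), an equilibrium constant if the exchange has relaxed. The balance then reads: free monomer = (charge − chains − isomer − quenched)/(1 + ratio).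

Now read the columns at 20 min. Sunday's free monomer stands at 47.7%, and Tuesday's, midway between its rows at 15.0 min and 25.0 min, at 46.6%. Their mean gives my figure for autumn, 47.1%. The same mean for chains plus isomer is 15.4%. Carrying on the growth of both runs' last stretches to 40 min gives 26.2%. For dusk, grant that the protic impurity is used up entirely. With the ratio at its low end, the balance then gives an estimate, not a bound, of 33.7% free monomer, more than the carried-on figure for chains and isomer together.

The forecast says free monomer at 47% for autumn and free monomer at 37.5% for dusk, above my estimate. In its words: “Free monomer stays largest at both times.”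

The flasks give free monomer at 47.0% in autumn and free monomer at 36.4% in dusk.

    initiator → 2 initiating radical (k = 5.96 × 10⁻⁵ s⁻¹)
    free monomer + initiating radical → growing radical + monomer in chains (k = 9.92 × 10⁵ M⁻¹ s⁻¹)
    free monomer + growing radical → monomer in chains + growing radical, rate k3*[growing radical]*[free monomer] (k = 6110 M⁻¹ s⁻¹)
    2 growing radical → dead chain (k = 8.30 × 10⁷ M⁻¹ s⁻¹)
    free monomer ⇌ dormant form (K = 0.330, k = 0.00126 s⁻¹)
    protic impurity + free monomer → quenched substrate (k = 0.00169 M⁻¹ s⁻¹)
    monomer in chains ⇌ isomer of the product (K = 0.520, k = 3.30 × 10⁻⁴ s⁻¹)

In autumn, free monomer and dormant form relax with a half-life of 2.27 min, short against the 20 min of the run. The dormant ratio at autumn's end is 0.355. In the neighbouring flask with 0.51 M of protic impurity it is 0.366, and free monomer, at 38.4%, still exceeds monomer in chains at 11.3%. The forecast's answer would fail with time: autumn's flask left to 200 min holds more monomer in chains, 38.0%, than free monomer, 9.91%.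

The runs stem from a simulated flask for an exercise, and the scatter is random.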